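## Retrosynthetic overview

1. Target ⇒ cut the ester C–O bond at C3: a C40 (3R)-carotenol plus an oleoyl donor; no C–C bond is made anywhere in the route.
2. The carotenol is used one unsaturation higher, as (3R)-3',4'-didehydro-β,β-caroten-3-ol, so that the acid expelled by O-acylation drives the 3',4'-reduction in the same flask.
3. That dodecaenol ⇐ acid dehydration/isomerisation of commercial (3R,3'R,6'R)-lutein, which supplies all 40 carbons, the all-E chain and the 3R carbinol.
4. Oleoyl donor ⇐ oleic acid + trifluoroacetic anhydride (mixed anhydride; the Z-alkene comes from oleic acid).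
5. Rings: none is formed; both six-membered rings come from lutein, and the ε-ring is converted into the second β-ring.

Assumption: crystalline marigold lutein (all-E, about 5% zeaxanthin, removed at compound 4) and 99% oleic acid are taken as cheap commercial materials.

## Route

Step 1
Reactants: 1 (3R,3'R,6'R)-lutein
Product: 4 (3R)-3',4'-didehydro-β,β-caroten-3-ol, via β,γ-anhydrolutein 2 (not isolated), via β,ε-anhydrolutein 3 (not isolated)
Conditions: H2SO4 (cat.), n-PrOH/H2O, 88 °C, N2, dark, 20 h; SiO2 plug, crystallise (CH2Cl2/hexane)
Reagents that add atoms: none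
Why: Acid-catalysed E1 dehydration in which only the allylic 3'-OH ionises, followed by reversible protonation that funnels the kinetic dienes 2 and 3 to the fully conjugated dodecaene 4 under thermodynamic control; the non-allylic 3R carbinol and the all-E chain are untouched and no stereocentre is formed (C6' is deliberately destroyed).

Step 2
Reactants: 5 oleic acid
Product: 6 oleic trifluoroacetic anhydride
Conditions: (CF3CO)2O (1.05 equiv), CH2Cl2, 0 → 20 °C, 30 min, N2; solution (6 + 1 equiv CF3CO2H) used at once
Reagents that add atoms: trifluoroacetic anhydride, O=C(OC(=O)C(F)(F)F)C(F)(F)F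
Why: Anhydride exchange (mixed-anhydride formation by acyl transfer from the more electrophilic perfluoro anhydride) is fast and essentially quantitative, and the isolated Z-alkene does not add CF3CO2H on this time scale at or below 20 °C.

Step 3
Reactants: 4 (3R)-3',4'-didehydro-β,β-caroten-3-ol; 6 oleic trifluoroacetic anhydride
Product: 8 (3R)-β-cryptoxanthin oleate, via (3R)-3',4'-didehydro-β-cryptoxanthin oleate 7 (not isolated)
Conditions: 4, Me3N·BH3 (3 equiv), CH2Cl2, −20 °C; add solution of 6 (1.5 equiv, carries 1.5 equiv CF3CO2H), 20 min; then 20 °C, 4 h, N2, dark, no further acid; aq. NaHCO3; SiO2 (1% Et3N), then acetone/EtOH, −20 °C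
Reagents that add atoms: none
Why: Proposed new method: acid-relay acylative ionic hydrogenation, in which the 3-OH of 4 attacks the oleoyl carbonyl of 6 (trifluoroacetate is the better leaving group) to form the ester C–O bond with retention at C3 (the C3–O bond is never broken) within minutes, and the CF3CO2H released, together with the equivalent carried from step 2, then protonates the dodecaene of 7 at its terminus C3' to give the fully delocalised polyenyl cation that Me3N·BH3 quenches by hydride transfer to C4', forming only CH2 groups and leaving the undecaene, the ester and the isolated Z-alkene untouched; the closest known reaction types are carboxylic–trifluoroacetic mixed-anhydride esterification and the CF3CO2H/amine-borane ionic hydrogenation of anhydroluteins, which have not been coupled so that the acylation by-product is the only acid for the reduction.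

## Compound list

1 | (3R,3'R,6'R)-lutein, all-E (3R,3'R,6'R)-β,ε-carotene-3,3'-diol | O[C@@H]1CC(C)=C(/C=C/C(C)=C/C=C/C(C)=C/C=C/C=C(C)/C=C/C=C(C)/C=C/[C@H]2C(C)=C[C@H](O)CC2(C)C)C(C)(C)C1 | starting material

2 | β,γ-anhydrolutein, (3R,6'R)-3',4'-didehydro-β,γ-caroten-3-ol (exocyclic methylene at C5') | O[C@@H]1CC(C)=C(/C=C/C(C)=C/C=C/C(C)=C/C=C/C=C(C)/C=C/C=C(C)/C=C/[C@H]2C(=C)C=CCC2(C)C)C(C)(C)C1 | intermediate

3 | β,ε-anhydrolutein, (3R,6'S)-2',3'-didehydro-β,ε-caroten-3-ol (C6' unchanged in space from 1; only the descriptor letter changes) | O[C@@H]1CC(C)=C(/C=C/C(C)=C/C=C/C(C)=C/C=C/C=C(C)/C=C/C=C(C)/C=C/[C@H]2C(C)=CC=CC2(C)C)C(C)(C)C1 | intermediate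

4 | (3R)-3',4'-didehydro-β,β-caroten-3-ol, all-E (the fully conjugated anhydrolutein) | O[C@@H]1CC(C)=C(/C=C/C(C)=C/C=C/C(C)=C/C=C/C=C(C)/C=C/C=C(C)/C=C/C2=C(C)C=CCC2(C)C)C(C)(C)C1 | intermediate

5 | oleic acid, (9Z)-octadec-9-enoic acid | CCCCCCCC/C=C\CCCCCCCC(=O)O | starting material

6 | oleic trifluoroacetic anhydride, (9Z)-octadec-9-enoic trifluoroacetic anhydride | CCCCCCCC/C=C\CCCCCCCC(=O)OC(=O)C(F)(F)F | intermediate

7 | (3R)-3',4'-didehydro-β-cryptoxanthin oleate, (3R)-3',4'-didehydro-β,β-caroten-3-yl (9Z)-octadec-9-enoate | CCCCCCCC/C=C\CCCCCCCC(=O)O[C@@H]1CC(C)=C(/C=C/C(C)=C/C=C/C(C)=C/C=C/C=C(C)/C=C/C=C(C)/C=C/C2=C(C)C=CCC2(C)C)C(C)(C)C1 | intermediate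

8 | (3R)-β-cryptoxanthin oleate, (3R)-β,β-caroten-3-yl (9Z)-octadec-9-enoate, all-E (CNP0152321.1) | CCCCCCCC/C=C\CCCCCCCC(=O)O[C@@H]1CC(C)=C(/C=C/C(C)=C/C=C/C(C)=C/C=C/C=C(C)/C=C/C=C(C)/C=C/C2=C(C)CCCC2(C)C)C(C)(C)C1 | target

## Step count and risk

Total step count: 3. Longest linear sequence: 2 (steps 1 and 3; step 2 is a one-step branch).

Steps most likely to fail, in order:

Step 3 (proposed new step). Risks: some O-trifluoroacetylation instead of O-oleoylation, acid damage or E/Z scrambling of the polyene before hydride capture, hydride delivery to a position other than C4', and too little relayed acid. The fallback uses known chemistry only; it sets out from 4 and comes back to the route at 8. Compound 4 is reduced under the reported ionic-hydrogenation conditions for anhydroluteins (CF3CO2H 3.5 equiv, Me3N·BH3 3 equiv, CH2Cl2, 20 °C) to (3R)-β-cryptoxanthin F1, which is crystallised to all-E purity. F1 is then esterified with oleic acid 5 under Steglich conditions (N,N'-diisopropylcarbodiimide, cat. DMAP, CH2Cl2, 0 → 20 °C) to give 8.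

Step 1. Risks: incomplete isomerisation of 2 and 3 to 4, and Z-isomers or decomposition from prolonged hot acid. The fallback sets out from 1 and comes back at 4. The two events are separated: 1 is dehydrated at 20 °C with a trace of HCl in THF/H2O only as far as the kinetic diene mixture (2 and 3 with some 4), which is isolated by precipitation. The double bonds are then moved into conjugation with base instead of acid (KOH, DMSO, 70 °C, the type of conditions that converts lutein into zeaxanthin): deprotonation at the doubly allylic C6' and reprotonation at the ring terminus gives 4. No new compound is made.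

Step 2. Risks: the mixed anhydride disproportionates to oleic anhydride and trifluoroacetic anhydride (which would trifluoroacetylate 4), or is hydrolysed by moisture. The fallback sets out from 5 and comes back at 7. Oleic acid is converted with oxalyl chloride and cat. DMF in CH2Cl2 into oleoyl chloride F2, a defined and storable acyl donor. F2 (1.2 equiv) with pyridine (1.3 equiv) acylates 4 at 0 °C to 7. In the same flask Me3N·BH3 (3 equiv) and separately metered CF3CO2H (4.5 equiv, the first 1.3 equiv neutralise pyridine) then reduce 7 to 8.

## Further compounds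

F1 | step 3 | (3R)-β-cryptoxanthin, (3R)-β,β-caroten-3-ol, all-E | O[C@@H]1CC(C)=C(/C=C/C(C)=C/C=C/C(C)=C/C=C/C=C(C)/C=C/C=C(C)/C=C/C2=C(C)CCCC2(C)C)C(C)(C)C1
F0 | step 1 | none | none
F2 | step 2 | oleoyl chloride, (9Z)-octadec-9-enoyl chloride | CCCCCCCC/C=C\CCCCCCCC(=O)Cl
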